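The numbers in the tables were computed for substances that don't exist, and the scatter is random.

If gas must cross into the liquid before it reacts, I have two resistances in series, so I solve each end and join them.

| setting | ash | birch | flask |
|---|---|---|---|
| starting material | 0.20 M | 0.30 M | 0.20 M |
| gas | 11 mM (held) | 11 mM (held) | 11 mM (held) |
| remark | the very flask that is asked about, followed so far | run made earlier |  |
| time |  |  | 3.0 min |

ash run (percent of the starting material charged)

| time / s | first product / % | starting material / % |
|---|---|---|
| 10.0 | 2.9 | 98.7 |
| 15.0 | 0.3 | 98.1 |
| 25.0 | 2.8 | 98.7 |
| 50.0 | 5.2 | 94.4 |
| 90.0 | 8.8 | 88.0 |

birch run (percent of the starting material charged)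

| time / min | first product / % | starting material / % |
|---|---|---|
| 0.667 | 3.0 | 98.2 |
| 1.33 | 6.6 | 92.3 |
| 2.00 | 9.4 | 90.1 |
| 2.50 | 11.2 | 86.8 |
| 3.00 | 13.8 | 81.9 |

(readings scatter by 1 percentage point)

1. the first product standing at 3.0 min, as a percentage of the starting material charged
2. the change that raises the amount of first product at 3.0 min, in percent of the starting material charged most ("none" if none brings more than 2 percentage points) (theta / delta / none)
3. amount of first product at 3.0 min, in percent of the starting material charged, after delta

- at the start none of the gas is in solution

- theta: doubling the transfer coefficient of the gas, all else as stated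
- delta: doubling the saturation concentration of gas, all else as stated

With much starting material, the rate stands at a ceiling, the transfer rate into gas-free liquid. With little, the rate follows the charge. Joined: rate = ceiling × charge / (charge + half-speed charge).

Up to its last reading, ash lost starting material at 16.0 mM min⁻¹, birch at 18.1 mM min⁻¹. The charge rose by a factor 1.50, the rate by 1.13. The charge at which the two resistances are equal then reads 0.107 M; I call it the half-speed charge. The ceiling reads 24.5 mM min⁻¹. Each reading has a scatter of 1 percentage point, so both are rough.

Now the ladder for the flask. Dissolved gas is eaten in about 0.239 min. It is refilled more slowly, in about 0.448 min. Both are shorter than the 3.0 min run, so dissolved gas soon holds near 3.83 mM. Turning over the charge takes 12.5 min, longer than the run, so the charge falls slowly.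

This gives a pseudo-first-order decay, and I expect 78.7% of the starting material left. The asked time is twice the last ash time, so doubling the last ash reading gives 17.6% first product. But the ash balance already lacks 3.2 points, so I commit to a little less. Delta doubles the ceiling and keeps the half-speed charge, so the rate rises by a factor 2. Theta doubles both, so the rate rises by a factor 1.48. I choose delta.

The forecast, reading “Rate barely follows starting material”, gives 16%, delta and 24%.

The flask gives 15.7%; delta adds 5.9 points, theta 3.7 points, and 21.6% stands after delta.

    starting material + reagent → first product + by-product (k = 20.0 L mol⁻¹ min⁻¹)
    reagent + first product → double product + by-product (k = 46.0 L mol⁻¹ min⁻¹)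
    reagent + double product → tris adduct + by-product (k = 11.0 L mol⁻¹ min⁻¹)
    gas ⇌ reagent, rate k4*(csat - [reagent]) (kL = 2.50 min⁻¹)

The dissolved gas is the reagent. The flask keeps 80% of its starting material, against my 78.7%. The neighbour flask is charged with 0.050 M of starting material, less than the half-speed charge. The same decay gives 62.5% left there. The neighbour flask keeps 66%, and its first product stands at 21.1%.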